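In a one-step world every enzyme charged would work, and the rate would simply scale with that charge, but this flask, the ochre run carried on, has more in it.

| flask | starting material | second substrate | free enzyme | impurity | remark |
|---|---|---|---|---|---|
| ochre | 0.058 M | 0.087 M | 8.7 µM | 2.6 µM | the very flask that is asked about, followed so far |
| red | 0.029 M | 0.087 M | 8.7 µM | 2.6 µM | run made earlier |
| flask | 0.058 M | 0.0870 M | 8.7 µM | 2.6 µM |  |

| run | time / min | target / % | starting material / % |
|---|---|---|---|
| ochre | 0.250 | 1 | 99 |
| ochre | 0.667 | 1 | 101 |
| ochre | 1.33 | 4 | 97 |
| ochre | 2.00 | 5 | 96 |
| ochre | 2.50 | 5 | 96 |
| red | 1.33 | 3 | 99 |
| red | 4.00 | 6 | 94 |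
| red | 8.00 | 10 | 86 |
| red | 10.0 | 19 | 83 |
| red | 15.0 | 24 | 75 |

(scatter of a reading: 2 percentage points)

- apparent order in second substrate when 30% of the starting material are converted (percent change of the rate of making target for one percent more second substrate charged)

- no earlier run changes the charge of second substrate; that part of a forecast is a guess

Both runs held second substrate at 0.087 M, so they gave me no slope in it, and I turned to two amounts in the flask, the enzyme charged, 8.7 µM, and the impurity charged, 2.6 µM. Reckoning on my own, I took it that each impurity removes one free enzyme; the enzyme charged exceeds the impurity, so impurity is the limiting reagent of that loss. What stays is the working share, the fraction of the enzyme charged that still goes round, one minus the ratio of those two amounts: 70.1%. I read an order in second substrate as the part of that working share that waits for second substrate, but the runs could not show me that part, so I committed to the working share and to no order.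

The forecast put the order at 0.45: “I guess an intermediate value, with a wide range.”

The flask gave 0.20.

    starting material + free enzyme ⇌ first complex (K = 46.0 /M, k = 3500 /M/s)
    first complex → loaded enzyme + first product (k = 4.70 /s)
    second substrate + loaded enzyme ⇌ second complex (K = 34.0 /M, k = 980 /M/s)
    second complex → free enzyme + target (k = 3.40 /s)
    free enzyme + impurity → spent catalyst (k = 18000 /M/s)
    starting material + first product → side product (k = 0.0160 /M/s)

In the flask at 15.0 min, impurity stood at 0% and spent catalyst at 29.9%, the complement of my working share. Loaded enzyme, the form waiting for second substrate, then held 11.7% of the catalyst charged, which is 16.7% of the working share at that moment, while the order of 0.20 belongs to 24.3 min. The run without the path from free enzyme + impurity to spent catalyst reached 1.42 times the actual rate at 30% conversion, a part of what holds this rate down, and its apparent order in free enzyme at that conversion was 1.0 against 1.4 in the flask.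

Readings and results stem from a simulated flask for an exercise; the scatter is artificial.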